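**Strategy.** The route rests on cutting the C2–C1' bond that joins ring C to ring B. C2 is a benzylic carbon β to the C4 ketone, so it is made by enantioselective rhodium-catalysed 1,4-addition of a ring B arylboronic acid to the C2=C3 enone of a flat, achiral 5,7-bis(MOM)-6-prenylchromone. This sets the C2 stereocentre in one operation; the C3 hydroxyl is then added trans by enolate oxidation. Both partners come from mirror-symmetric arenes (2-prenylphloroglucinol with O1 para to the prenyl group, and 2-geranylresorcinol), so no 6- versus 8-prenyl or ring B regiochemistry question arises.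

Key step: step 12

**Remarks on the chemistry.**
- MOM = methoxymethyl; prenyl = 3-methylbut-2-en-1-yl; geranyl = (2E)-3,7-dimethylocta-2,6-dien-1-yl.
- (S)-MeO-F12-BIPHEP = (S)-(6,6'-dimethoxybiphenyl-2,2'-diyl)bis[bis(3,4,5-trifluorophenyl)phosphine], assumed available in both antipodes.
- Assumption: the (S)-ligand is taken to deliver the aryl group to the chromone face that gives (2S), by analogy with (S)-configured biaryl bisphosphine–rhodium arylations of cyclic enones. Should the sense be the reverse, the (R)-ligand is used in the same procedure.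

**Ring A and ring C: the chromone**

Step 1
Reactants: 1 phloroglucinol
Product: 2 5-[(triisopropylsilyl)oxy]benzene-1,3-diol
Conditions: 1 (3 equiv), TIPSCl (1 equiv), imidazole (1.2 equiv), DMF, 0 °C to rt; excess 1 removed by aqueous wash
Reagents that add atoms: chlorotriisopropylsilane CC(C)[Si](Cl)(C(C)C)C(C)C
Why: O-silylation of a phenol with the silyl chloride as limiting reagent against an excess of the cheap, water-soluble triol should give mainly the mono-ether, the bulky silyl group further slowing a second silylation.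

Step 2
Reactants: 2 5-[(triisopropylsilyl)oxy]benzene-1,3-diol
Product: 3 [3,5-bis(methoxymethoxy)phenoxy]triisopropylsilane
Conditions: MOMCl (2.6 equiv), i-Pr2NEt (3.5 equiv), CH2Cl2, 0 °C to rt
Reagents that add atoms: chloromethyl methyl ether COCCl
Why: Amine-mediated O-alkylation (Williamson-type acetal ether formation) of both free phenols should proceed cleanly, the aryl silyl ether being stable to the hindered amine base.

Step 3
Reactants: 3 [3,5-bis(methoxymethoxy)phenoxy]triisopropylsilane; 4 prenyl bromide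
Product: 6 [3,5-bis(methoxymethoxy)-4-(3-methylbut-2-en-1-yl)phenoxy]triisopropylsilane, via aryllithium 5 (not isolated)
Conditions: n-BuLi (1.15 equiv), THF, 0 °C, 1 h; CuI (10 mol %), then 4 (1.3 equiv), −78 °C to rt
Reagents that add atoms: none
Why: Directed ortho-metalation should occur at the only C–H flanked by two coordinating MOM ethers (the bulky, non-coordinating silyl ether shields its own neighbours), and copper-catalysed SN2 allylation at the primary carbon of prenyl bromide then installs the linear prenyl group.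

Step 4
Reactants: 6 [3,5-bis(methoxymethoxy)-4-(3-methylbut-2-en-1-yl)phenoxy]triisopropylsilane
Product: 7 3,5-bis(methoxymethoxy)-4-(3-methylbut-2-en-1-yl)phenol
Conditions: TBAF (1.1 equiv), THF, 0 °C; pH 7 phosphate buffer
Reagents that add atoms: none
Why: Fluoride-induced desilylation of an aryl silyl ether is fast and leaves the MOM acetals and the alkene untouched.

Step 5
Reactants: 7 3,5-bis(methoxymethoxy)-4-(3-methylbut-2-en-1-yl)phenol
Product: 8 6-hydroxy-2,4-bis(methoxymethoxy)-3-(3-methylbut-2-en-1-yl)benzaldehyde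
Conditions: MgCl2 (2 equiv), Et3N (4 equiv), (CH2O)n (6 equiv), MeCN, 80 °C; cold aq citric acid work-up
Reagents that add atoms: paraformaldehyde (as formaldehyde) C=O
Why: The magnesium-phenoxide-directed ortho-formylation (Casnati–Skattebøl reaction) is specific for the position next to the free hydroxyl, the two ortho positions are equivalent by symmetry and the para position is blocked, so one salicylaldehyde should result under non-acidic conditions that spare the MOM ethers.

Step 6
Reactants: 8 6-hydroxy-2,4-bis(methoxymethoxy)-3-(3-methylbut-2-en-1-yl)benzaldehyde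
Product: 9 racemic 2-(1-hydroxyprop-2-yn-1-yl)-3,5-bis(methoxymethoxy)-4-(3-methylbut-2-en-1-yl)phenol
Conditions: HC≡CMgBr (3 equiv), THF, 0 °C to rt; pH 7 buffer at 0 °C; used crude at once
Reagents that add atoms: ethynylmagnesium bromide C#C[Mg]Br
Why: After the first equivalent has deprotonated the phenol, 1,2-addition of the small alkynyl Grignard reagent to the aldehyde should give the propargylic alcohol, whose stereocentre is racemic and is erased in the next step.

Step 7
Reactants: 9 racemic 2-(1-hydroxyprop-2-yn-1-yl)-3,5-bis(methoxymethoxy)-4-(3-methylbut-2-en-1-yl)phenol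
Product: 10 1-[6-hydroxy-2,4-bis(methoxymethoxy)-3-(3-methylbut-2-en-1-yl)phenyl]prop-2-yn-1-one
Conditions: activated MnO2 (15 equiv), CH2Cl2, rt; filtered through Celite and used directly
Reagents that add atoms: none
Why: MnO2 oxidation is selective for the doubly activated benzylic–propargylic alcohol and should leave the phenol, the MOM ethers and the prenyl alkene alone.

Step 8
Reactants: 10 1-[6-hydroxy-2,4-bis(methoxymethoxy)-3-(3-methylbut-2-en-1-yl)phenyl]prop-2-yn-1-one
Product: 12 5,7-bis(methoxymethoxy)-6-(3-methylbut-2-en-1-yl)-4H-chromen-4-one, via enaminone 11 (not isolated)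
Conditions: Et2NH (3 equiv), EtOH, rt then 60 °C
Reagents that add atoms: none
Why: Conjugate addition of the secondary amine to the terminal ynone gives a β-aminoenone, to whose β-carbon the ortho phenol adds with loss of diethylamine (addition–elimination, 6-endo oxa-Michael closure), which should give the chromone without acid and without the competing 5-exo closure.

**Ring B: the boronic acid**

Step 9
Reactants: 13 resorcinol
Product: 14 1,3-bis(methoxymethoxy)benzene
Conditions: MOMCl (2.6 equiv), i-Pr2NEt (3.5 equiv), CH2Cl2, 0 °C to rt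
Reagents that add atoms: chloromethyl methyl ether COCCl
Why: Standard amine-mediated bis-O-alkylation of a phenol with chloromethyl methyl ether.

Step 10
Reactants: 14 1,3-bis(methoxymethoxy)benzene; 15 geranyl bromide
Product: 17 2-[(2E)-3,7-dimethylocta-2,6-dien-1-yl]-1,3-bis(methoxymethoxy)benzene, via aryllithium 16 (not isolated)
Conditions: n-BuLi (1.1 equiv), THF, 0 °C to rt, 1 h; CuI (10 mol %), then 15 (1.2 equiv), −78 °C to rt
Reagents that add atoms: none
Why: Directed ortho-metalation at C2 between the two MOM ethers followed by copper-catalysed SN2 allylation should give the 2-geranyl arene with the (E)-alkene carried over unchanged from geranyl bromide.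

Step 11
Reactants: 17 2-[(2E)-3,7-dimethylocta-2,6-dien-1-yl]-1,3-bis(methoxymethoxy)benzene
Product: 20 {3-[(2E)-3,7-dimethylocta-2,6-dien-1-yl]-2,4-bis(methoxymethoxy)phenyl}boronic acid, via aryllithium 18 (not isolated), via lithium aryltriisopropoxyborate 19 (not isolated)
Conditions: n-BuLi (1.3 equiv), TMEDA (1.3 equiv), THF, −20 to 0 °C, 1.5 h; B(Oi-Pr)3 (2 equiv), −78 °C to rt; 1 M aq HCl to pH 6, 0 °C; used promptly
Reagents that add atoms: triisopropyl borate CC(C)OB(OC(C)C)OC(C)C; water O
Why: MOM-directed ortho-lithiation at C4 (equivalent to C6 by symmetry) followed by borate trapping and mild hydrolysis is the standard directed-metalation route to an ortho-alkoxy arylboronic acid.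

**Union and completion**

Step 12
Reactants: 12 5,7-bis(methoxymethoxy)-6-(3-methylbut-2-en-1-yl)-4H-chromen-4-one; 20 {3-[(2E)-3,7-dimethylocta-2,6-dien-1-yl]-2,4-bis(methoxymethoxy)phenyl}boronic acid
Product: 21 (2S)-2-{3-[(2E)-3,7-dimethylocta-2,6-dien-1-yl]-2,4-bis(methoxymethoxy)phenyl}-5,7-bis(methoxymethoxy)-6-(3-methylbut-2-en-1-yl)-2,3-dihydro-4H-chromen-4-one
Conditions: [RhCl(C2H4)2]2 (2.5 mol %), (S)-MeO-F12-BIPHEP (5.5 mol %), aq KOH (10 mol %), toluene/H2O 20:1, 30 °C; 20 (2.5 equiv) added in three portions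
Reagents that add atoms: none
Why: The hydroxo-rhodium bisphosphine complex takes the aryl group from boron by transmetalation, the aryl-rhodium species binds the chromone C2=C3 bond and inserts it so that the aryl group ends on C2 and an oxa-π-allyl rhodium enolate forms, and water protonates this enolate to release the flavanone and regenerate the hydroxo complex. The closest known reaction type is the Hayashi–Miyaura asymmetric conjugate addition of arylboronic acids as applied to chromones with electron-poor bisphosphine ligands. No ring closes, because ring C is already in place and only the C2–C1' bond forms. The new C2 stereocentre is controlled by the chiral ligand on rhodium, which distinguishes the two enantiotopic faces of the planar, achiral chromone and is expected to give (2S). The step needs 1,4- over 1,2-addition and reaction at the enone only, which the soft aryl-rhodium nucleophile and the absence of any other activated alkene secure, the three trisubstituted prenyl and geranyl alkenes not being substrates for insertion. The boronic acid has only one ortho substituent, and the nearly neutral, low-temperature medium should prevent retro-oxa-Michael opening of the product, which would racemise C2.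

Step 13
Reactants: 21 (2S)-2-{3-[(2E)-3,7-dimethylocta-2,6-dien-1-yl]-2,4-bis(methoxymethoxy)phenyl}-5,7-bis(methoxymethoxy)-6-(3-methylbut-2-en-1-yl)-2,3-dihydro-4H-chromen-4-one
Product: 23 (2R,3R)-2-{3-[(2E)-3,7-dimethylocta-2,6-dien-1-yl]-2,4-bis(methoxymethoxy)phenyl}-3-hydroxy-5,7-bis(methoxymethoxy)-6-(3-methylbut-2-en-1-yl)-2,3-dihydro-4H-chromen-4-one, via sodium enolate 22 (not isolated)
Conditions: NaN(SiMe3)2 (1.15 equiv), THF, −78 °C, 20 min; trans-2-(phenylsulfonyl)-3-phenyloxaziridine (1.5 equiv), −78 °C, 30 min; AcOH quench at −78 °C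
Reagents that add atoms: trans-2-(phenylsulfonyl)-3-phenyloxaziridine O=S(=O)(c1ccccc1)N1OC1c1ccccc1
Why: Kinetic enolisation toward C3 (the only α-CH2) and Davis enolate hydroxylation, which ignores isolated alkenes, should deliver oxygen to the enolate face opposite the C2 aryl group (substrate control), giving the 2,3-trans isomer that is also the more stable one, while the low temperature disfavours β-elimination of the ring oxygen; C2 is untouched and becomes (R) only by the change in CIP priorities.

Step 14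
Reactants: 23 (2R,3R)-2-{3-[(2E)-3,7-dimethylocta-2,6-dien-1-yl]-2,4-bis(methoxymethoxy)phenyl}-3-hydroxy-5,7-bis(methoxymethoxy)-6-(3-methylbut-2-en-1-yl)-2,3-dihydro-4H-chromen-4-one
Product: 24 (2R,3R)-2-{3-[(2E)-3,7-dimethylocta-2,6-dien-1-yl]-2,4-dihydroxyphenyl}-3,5,7-trihydroxy-6-(3-methylbut-2-en-1-yl)-2,3-dihydro-4H-chromen-4-one (CNP0166115.1)
Conditions: 3 M aq HCl/MeOH 1:5, 40 °C, stopped on completion; aq NaHCO3
Reagents that add atoms: none
Why: Acid-catalysed transacetalisation to methanol removes all four aryl MOM ethers under conditions mild enough that the trisubstituted alkenes should not cyclise onto the neighbouring phenols and the trans C2/C3 configuration should be kept.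

**Compound list**

1 | phloroglucinol | Oc1cc(O)cc(O)c1 | starting material
2 | 5-[(triisopropylsilyl)oxy]benzene-1,3-diol | CC(C)[Si](Oc1cc(O)cc(O)c1)(C(C)C)C(C)C | intermediate
3 | [3,5-bis(methoxymethoxy)phenoxy]triisopropylsilane | COCOc1cc(OCOC)cc(O[Si](C(C)C)(C(C)C)C(C)C)c1 | intermediate
4 | prenyl bromide (1-bromo-3-methylbut-2-ene) | CC(C)=CCBr | starting material
5 | [2,6-bis(methoxymethoxy)-4-(triisopropylsilyloxy)phenyl]lithium | [Li]c1c(OCOC)cc(O[Si](C(C)C)(C(C)C)C(C)C)cc1OCOC | intermediate
6 | [3,5-bis(methoxymethoxy)-4-(3-methylbut-2-en-1-yl)phenoxy]triisopropylsilane | COCOc1cc(O[Si](C(C)C)(C(C)C)C(C)C)cc(OCOC)c1CC=C(C)C | intermediate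
7 | 3,5-bis(methoxymethoxy)-4-(3-methylbut-2-en-1-yl)phenol | COCOc1cc(O)cc(OCOC)c1CC=C(C)C | intermediate
8 | 6-hydroxy-2,4-bis(methoxymethoxy)-3-(3-methylbut-2-en-1-yl)benzaldehyde | O=Cc1c(O)cc(OCOC)c(CC=C(C)C)c1OCOC | intermediate
9 | racemic 2-(1-hydroxyprop-2-yn-1-yl)-3,5-bis(methoxymethoxy)-4-(3-methylbut-2-en-1-yl)phenol | C#CC(O)c1c(O)cc(OCOC)c(CC=C(C)C)c1OCOC | intermediate
10 | 1-[6-hydroxy-2,4-bis(methoxymethoxy)-3-(3-methylbut-2-en-1-yl)phenyl]prop-2-yn-1-one | C#CC(=O)c1c(O)cc(OCOC)c(CC=C(C)C)c1OCOC | intermediate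
11 | (E)-3-(diethylamino)-1-[6-hydroxy-2,4-bis(methoxymethoxy)-3-(3-methylbut-2-en-1-yl)phenyl]prop-2-en-1-one | CCN(CC)/C=C/C(=O)c1c(O)cc(OCOC)c(CC=C(C)C)c1OCOC | intermediate
12 | 5,7-bis(methoxymethoxy)-6-(3-methylbut-2-en-1-yl)-4H-chromen-4-one | O=c1ccoc2cc(OCOC)c(CC=C(C)C)c(OCOC)c12 | intermediate
13 | resorcinol | Oc1cccc(O)c1 | starting material
14 | 1,3-bis(methoxymethoxy)benzene | COCOc1cccc(OCOC)c1 | intermediate
15 | geranyl bromide ((2E)-1-bromo-3,7-dimethylocta-2,6-diene) | CC(C)=CCC/C(C)=C/CBr | starting material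
16 | [2,6-bis(methoxymethoxy)phenyl]lithium | [Li]c1c(OCOC)cccc1OCOC | intermediate
17 | 2-[(2E)-3,7-dimethylocta-2,6-dien-1-yl]-1,3-bis(methoxymethoxy)benzene | CC(C)=CCC/C(C)=C/Cc1c(OCOC)cccc1OCOC | intermediate
18 | {3-[(2E)-3,7-dimethylocta-2,6-dien-1-yl]-2,4-bis(methoxymethoxy)phenyl}lithium | CC(C)=CCC/C(C)=C/Cc1c(OCOC)ccc([Li])c1OCOC | intermediate
19 | lithium {3-[(2E)-3,7-dimethylocta-2,6-dien-1-yl]-2,4-bis(methoxymethoxy)phenyl}tris(propan-2-yloxy)borate | CC(C)=CCC/C(C)=C/Cc1c(OCOC)ccc([B-](OC(C)C)(OC(C)C)OC(C)C)c1OCOC.[Li+] | intermediate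
20 | {3-[(2E)-3,7-dimethylocta-2,6-dien-1-yl]-2,4-bis(methoxymethoxy)phenyl}boronic acid | CC(C)=CCC/C(C)=C/Cc1c(OCOC)ccc(B(O)O)c1OCOC | intermediate
21 | (2S)-2-{3-[(2E)-3,7-dimethylocta-2,6-dien-1-yl]-2,4-bis(methoxymethoxy)phenyl}-5,7-bis(methoxymethoxy)-6-(3-methylbut-2-en-1-yl)-2,3-dihydro-4H-chromen-4-one | CC(C)=CCC/C(C)=C/Cc1c(OCOC)ccc([C@H]2Oc3cc(OCOC)c(CC=C(C)C)c(OCOC)c3C(=O)C2)c1OCOC | intermediate
22 | sodium enolate of 21 (sodium (2S)-2-aryl-5,7-bis(methoxymethoxy)-6-prenyl-2H-chromen-4-olate) | CC(C)=CCC/C(C)=C/Cc1c(OCOC)ccc([C@H]2Oc3cc(OCOC)c(CC=C(C)C)c(OCOC)c3C([O-])=C2)c1OCOC.[Na+] | intermediate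
23 | (2R,3R)-2-{3-[(2E)-3,7-dimethylocta-2,6-dien-1-yl]-2,4-bis(methoxymethoxy)phenyl}-3-hydroxy-5,7-bis(methoxymethoxy)-6-(3-methylbut-2-en-1-yl)-2,3-dihydro-4H-chromen-4-one | CC(C)=CCC/C(C)=C/Cc1c(OCOC)ccc([C@H]2Oc3cc(OCOC)c(CC=C(C)C)c(OCOC)c3C(=O)[C@@H]2O)c1OCOC | intermediate
24 | (2R,3R)-2-{3-[(2E)-3,7-dimethylocta-2,6-dien-1-yl]-2,4-dihydroxyphenyl}-3,5,7-trihydroxy-6-(3-methylbut-2-en-1-yl)-2,3-dihydro-4H-chromen-4-one (CNP0166115.1) | CC(C)=CCC/C(C)=C/Cc1c(O)ccc([C@H]2Oc3cc(O)c(CC=C(C)C)c(O)c3C(=O)[C@@H]2O)c1O | target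

**Step count and risks**

Total step count: 14. Longest linear sequence: 11 steps (steps 1 to 8, then 12 to 14); the ring B branch is 3 steps (9 to 11).

Steps most likely to fail:

Step 12. Aryl transfer from the hindered, electron-rich boronic acid may be slow, so that protodeboronation outruns insertion into the electron-rich 5-alkoxychromone, or the enantioface discrimination may be insufficient. The fallback builds ring C in the classical way and resolves; it sets out from aldehyde 8 and aryllithium 18 and returns at flavanone 21. MeMgBr adds to 8 to give racemic 2-(1-hydroxyethyl)-3,5-bis(methoxymethoxy)-4-(3-methylbut-2-en-1-yl)phenol F1, and MnO2 oxidation gives 1-[6-hydroxy-2,4-bis(methoxymethoxy)-3-(3-methylbut-2-en-1-yl)phenyl]ethan-1-one F2. Aryllithium 18 is quenched with DMF to give 3-[(2E)-3,7-dimethylocta-2,6-dien-1-yl]-2,4-bis(methoxymethoxy)benzaldehyde F3. Claisen–Schmidt condensation of F2 with F3 (KOH, EtOH) gives the (E)-2'-hydroxychalcone F4, and oxa-Michael closure through the single free phenol (NaOAc, EtOH, reflux) gives the racemic tetra-MOM flavanone F5. Kinetic resolution by asymmetric transfer hydrogenation (RhCl(Cp*)[(R,R)-TsDPEN], HCO2H/Et3N, EtOAc) is expected to reduce the (2R)-enantiomer to the (2R,4R)-cis-flavan-4-ol F6 and to leave (2S)-flavanone 21 (the other TsDPEN antipode being used if it proves to be the one matched to 2R).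

Step 13. The metal enolate may expel the ring oxygen (ring opening to the chalcone phenoxide, which erodes the C2 configuration) or be captured by the sulfonimine formed from the oxidant. The fallback avoids any free enolate; it sets out from 21 and returns at 23. Soft enolisation (TMSOTf, Et3N, CH2Cl2, 0 °C) gives the (2S)-4-(trimethylsilyloxy)-2H-chromene silyl enol ether F7. Neutral Rubottom-type oxidation with the same N-sulfonyloxaziridine (CHCl3, 50 °C), anti to the C2 aryl group and followed by silyl shift, gives the (2R,3R)-3-(trimethylsilyloxy)flavanone F8. Mild methanolysis (citric acid, MeOH, 0 °C) then frees the C3 hydroxyl to give 23.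

Step 11. The base may remove a proton from the doubly activated benzylic–allylic CH2 of the geranyl chain, which lies between the two MOM ethers, in competition with ring metalation, and the boronic acid may lose boron during isolation. The fallback fixes the boron position with a halogen before the chain is attached; it sets out from 14 and returns at aryllithium 18, which is carried on to 20 as in step 11. Bromination of 14 para to one MOM ether (NBS, MeCN, 0 °C) gives 1-bromo-2,4-bis(methoxymethoxy)benzene F9. LiN(i-Pr)2 (THF, −78 °C) removes the proton between the two MOM ethers to give [3-bromo-2,6-bis(methoxymethoxy)phenyl]lithium F10, which is geranylated with 15 under CuI catalysis to give 1-bromo-3-[(2E)-3,7-dimethylocta-2,6-dien-1-yl]-2,4-bis(methoxymethoxy)benzene F11. Bromine–lithium exchange (n-BuLi, THF, −78 °C), much faster than any deprotonation, then gives 18.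

Further compounds
F1 | step 12 | racemic 2-(1-hydroxyethyl)-3,5-bis(methoxymethoxy)-4-(3-methylbut-2-en-1-yl)phenol | CC(O)c1c(O)cc(OCOC)c(CC=C(C)C)c1OCOC
F2 | step 12 | 1-[6-hydroxy-2,4-bis(methoxymethoxy)-3-(3-methylbut-2-en-1-yl)phenyl]ethan-1-one | CC(=O)c1c(O)cc(OCOC)c(CC=C(C)C)c1OCOC
F3 | step 12 | 3-[(2E)-3,7-dimethylocta-2,6-dien-1-yl]-2,4-bis(methoxymethoxy)benzaldehyde | CC(C)=CCC/C(C)=C/Cc1c(OCOC)ccc(C=O)c1OCOC
F4 | step 12 | (E)-3-{3-[(2E)-3,7-dimethylocta-2,6-dien-1-yl]-2,4-bis(methoxymethoxy)phenyl}-1-[6-hydroxy-2,4-bis(methoxymethoxy)-3-(3-methylbut-2-en-1-yl)phenyl]prop-2-en-1-one | CC(C)=CCC/C(C)=C/Cc1c(OCOC)ccc(/C=C/C(=O)c2c(O)cc(OCOC)c(CC=C(C)C)c2OCOC)c1OCOC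
F5 | step 12 | racemic 2-{3-[(2E)-3,7-dimethylocta-2,6-dien-1-yl]-2,4-bis(methoxymethoxy)phenyl}-5,7-bis(methoxymethoxy)-6-(3-methylbut-2-en-1-yl)-2,3-dihydro-4H-chromen-4-one | CC(C)=CCC/C(C)=C/Cc1c(OCOC)ccc(C2Oc3cc(OCOC)c(CC=C(C)C)c(OCOC)c3C(=O)C2)c1OCOC
F6 | step 12 | (2R,4R)-2-{3-[(2E)-3,7-dimethylocta-2,6-dien-1-yl]-2,4-bis(methoxymethoxy)phenyl}-5,7-bis(methoxymethoxy)-6-(3-methylbut-2-en-1-yl)-3,4-dihydro-2H-chromen-4-ol | CC(C)=CCC/C(C)=C/Cc1c(OCOC)ccc([C@@H]2Oc3cc(OCOC)c(CC=C(C)C)c(OCOC)c3[C@H](O)C2)c1OCOC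
F7 | step 13 | (2S)-2-{3-[(2E)-3,7-dimethylocta-2,6-dien-1-yl]-2,4-bis(methoxymethoxy)phenyl}-5,7-bis(methoxymethoxy)-6-(3-methylbut-2-en-1-yl)-4-(trimethylsilyloxy)-2H-chromene | CC(C)=CCC/C(C)=C/Cc1c(OCOC)ccc([C@H]2Oc3cc(OCOC)c(CC=C(C)C)c(OCOC)c3C(O[Si](C)(C)C)=C2)c1OCOC
F8 | step 13 | (2R,3R)-2-{3-[(2E)-3,7-dimethylocta-2,6-dien-1-yl]-2,4-bis(methoxymethoxy)phenyl}-5,7-bis(methoxymethoxy)-6-(3-methylbut-2-en-1-yl)-3-(trimethylsilyloxy)-2,3-dihydro-4H-chromen-4-one | CC(C)=CCC/C(C)=C/Cc1c(OCOC)ccc([C@H]2Oc3cc(OCOC)c(CC=C(C)C)c(OCOC)c3C(=O)[C@@H]2O[Si](C)(C)C)c1OCOC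
F9 | step 11 | 1-bromo-2,4-bis(methoxymethoxy)benzene | COCOc1ccc(Br)c(OCOC)c1
F10 | step 11 | [3-bromo-2,6-bis(methoxymethoxy)phenyl]lithium | [Li]c1c(OCOC)ccc(Br)c1OCOC
F11 | step 11 | 1-bromo-3-[(2E)-3,7-dimethylocta-2,6-dien-1-yl]-2,4-bis(methoxymethoxy)benzene | CC(C)=CCC/C(C)=C/Cc1c(OCOC)ccc(Br)c1OCOC
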